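A [target] curve that flattens invites one reading, a balance of forward and back steps, yet a flask that loses its starting material by another path flattens in the same way.

| flask | starting material | target | time |
|---|---|---|---|
| Sunday's | 200 mM |  |  |
| Thursday's | 600 mM |  |  |
| Monday's | 200 mM | 100 mM | 3.7 h |

| run | time / h | [target] / mM |
|---|---|---|
| Sunday's run | 0.28 | 15.6 |
| Sunday's run | 0.85 | 35.0 |
| Sunday's run | 1.6 | 50.7 |
| Sunday's run | 2.6 | 55.0 |
| Sunday's run | 3.7 | 58.4 |
| Thursday's run | 0.28 | 56.6 |
| Thursday's run | 0.85 | 131.7 |
| Thursday's run | 1.6 | 181.3 |
| Thursday's run | 2.6 | 210.2 |
| Thursday's run | 3.7 | 220.8 |

(scatter of a reading: 1 mM)

- order of the initial rate in [starting material], near the charge of the Sunday's run, the rate being that where two percent of its starting material are target (one fixed amount of target, the same in the runs compared)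
- target in the Monday's run at 3.7 h, as a share of the starting material charged

- Overall: starting material -> target.
- Constant volume, constant temperature.
- Bound and free are read together.
- An order is taken over about fifteen percent of the charge, up and down.
- A share of target counts the target that was charged too.

Two chemists dispute this curve. The first, who made the forecast, sees Sunday's and Thursday's runs relax at the same pace, about 1.04 h⁻¹, and concludes that “the kinetics look first-order and reversible”. To reconcile the two plateaus, this chemist sets about 54 mM of starting material aside, unread.

The second chemist works with the fraction left. At 3.7 h, Sunday's run has turned the fresh share, meaning target made over starting material charged, of 29.2%, which leaves 70.8% of its charge unaccounted for. Thursday's run has a fresh share of 36.8%, larger at the higher charge. This chemist holds that the rest of the charge left by other paths while target stayed inert, which is kinetic rather than thermodynamic control.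

At the first reading, 0.28 h, Thursday's run holds 3.63 times the target of Sunday's run for 3.00 times the charge. My own reckoning from that pair of readings, taken at one time and not at one amount of target, is an average order of 1.17 between the two charges.

They part over Monday's run. If target is inert, the 100 mM charged changes nothing for the starting material, and Monday's run, with Sunday's charge, adds the same fresh share. That gives 79.2%. The forecast, from the first view, gives 1.45 for the order and 50.6% for Monday's share, and both differ from my own figures.

The flask gives 1.4 and 79.5%. The forecast's Monday value is what a fit with decaying target gives.

    2 starting material ⇌ substrate dimer, settled at all times (8.260 L mol⁻¹)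
    substrate dimer → target + starting material (1.055 h⁻¹)
    starting material → decomposed substrate (0.5040 h⁻¹)
    2 starting material → homo dimer (4.068 L mol⁻¹ h⁻¹)

The first view keeps the early stretch of a run, near two percent turned, where its order of 1.45 stands within the margin of the flask's 1.4. Later, Monday's run makes 58.9 mM of new target, a fresh share of 29.5% against Sunday's 29.2%. Monday's share is held down by the joint loss of starting material to decomposed substrate and homo dimer: without the first loss it reaches 91.6%, and without the second 91.0%.

Readings and results are calculated with constants of no real substance, and the scatter is random.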